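**Retrosynthetic overview**

1. Target 23 ⇐ aldehyde 22 (enol acetylation at C1, oxygen anti to the diene) ⇐ acetal 21.
2. Key disconnection C2=C3: the nine-membered carbocycle of 21 is formed by Ramberg–Bäcklund contraction (loss of SO2) of the ten-membered cyclic sulfone 18. The enabling feature is the ring SO2 of the 10-oxa-4-thiabicyclo[7.2.1]dodecene, which sits between C2H2 and the allylic C3H2; the E-C4=C5 bond and the cis-bridging C7/C9 γ-lactone are already in place.
3. 18 ⇐ sulfide 17 ⇐ 16: the ten-membered thiacycle is closed at a C–S bond (C2 thiolate onto the C3 allylic chloride) on a trans,trans-γ-lactone whose two arms are cis.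
4. Lactone 8 ⇐ (S)-citronellal 4 + nitroalkene 3: organocatalytic Michael addition (C8–C9), catalyst-controlled propargylation (C6–C7), nitro-to-acid oxidation and lactonisation. E-C4=C5 comes from Zr-catalysed carboalumination; C2 from α-methylenation and thioacid addition.
5. Ring order: γ-lactone (step 4), then ten-membered thiacycle (step 11), then nine-membered carbocycle by contraction (step 13).

Key step: step 13

Remark on locants: C1–C10 in the text follow the target. C1 is the ring carbon bearing the acetoxymethylidene group, then C2=C3, C4=C5(CH3), C6H2, C7 (O-bearing), C8 (side-chain-bearing), C9 (lactone α-carbon); C10 is the side-chain methine.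

Remark on C1: from 15 to 22 (and in 13, 19, 20) C1 is expected as a mixture of both epimers. This is harmless because C1 becomes sp2 in step 15; the SMILES of these compounds leave that centre undefined.

**Step 1**
Reactants: 1 3-[(tert-butyldimethylsilyl)oxy]propanal
Product: 3 (E)-tert-butyldimethyl[(4-nitrobut-3-en-1-yl)oxy]silane, via nitro alcohol 2 (not isolated)
Conditions: MeNO2, KOt-Bu (cat.), THF/t-BuOH, 0 °C; then MsCl, Et3N, CH2Cl2, 0 °C
Reagents that add atoms: nitromethane, C[N+](=O)[O-]
Why: Henry addition followed by mesylation and E1cB elimination (nitroaldol condensation) should give the conjugated (E)-nitroalkene, the thermodynamically favoured isomer; no stereocentre is carried forward.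

**Step 2**
Reactants: 4 (S)-citronellal [(3S)-3,7-dimethyloct-6-enal]; 3 (E)-tert-butyldimethyl[(4-nitrobut-3-en-1-yl)oxy]silane
Product: 5 (2R,3R)-5-[(tert-butyldimethylsilyl)oxy]-2-[(2S)-6-methylhept-5-en-2-yl]-3-(nitromethyl)pentanal
Conditions: (S)-α,α-diphenylprolinol trimethylsilyl ether (10 mol%), 4-nitrophenol (10 mol%), toluene, 0 °C → rt
Reagents that add atoms: none
Why: Hayashi–Jørgensen enamine Michael addition: the anti-(E)-enamine of 4, shielded on one face by the CPh2OTMS group, adds to the nitroalkene through the usual synclinal transition state, so the catalyst sets both new centres (C8 and C9, syn adduct), while the remote C10 centre of citronellal has little influence.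

**Step 3**
Reactants: 5 (2R,3R)-5-[(tert-butyldimethylsilyl)oxy]-2-[(2S)-6-methylhept-5-en-2-yl]-3-(nitromethyl)pentanal
Product: 6 (4S,5R,6R)-8-[(tert-butyldimethylsilyl)oxy]-5-[(2S)-6-methylhept-5-en-2-yl]-6-(nitromethyl)oct-1-yn-4-ol
Conditions: allenylboronic acid pinacol ester, (S)-TRIP (5 mol%), 4 Å MS, toluene, −20 °C; aq. NaHCO3
Reagents that add atoms: allenylboronic acid pinacol ester, C=C=CB1OC(C)(C)C(C)(C)O1
Why: Chiral phosphoric acid-catalysed propargylation with an allenylboronate (SE2′, six-membered chair transition state with the catalyst hydrogen-bonded to the boronate): both α-substituents of 5 are secondary alkyl groups, so substrate bias is weak and the catalyst (the antipode of the one that adds to the Re face) should deliver the propargyl group to the Si face, setting C7 as S.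

**Step 4**
Reactants: 6 (4S,5R,6R)-8-[(tert-butyldimethylsilyl)oxy]-5-[(2S)-6-methylhept-5-en-2-yl]-6-(nitromethyl)oct-1-yn-4-ol
Product: 8 (3R,4R,5S)-3-{2-[(tert-butyldimethylsilyl)oxy]ethyl}-4-[(2S)-6-methylhept-5-en-2-yl]-5-(prop-2-yn-1-yl)oxolan-2-one, via hydroxy acid 7 (not isolated)
Conditions: NaNO2, AcOH, DMSO, 35 °C; then 1 M HCl, EtOAc, rt
Reagents that add atoms: sodium nitrite, [Na+].[O-]N=O
Why: Oxidative Nef-type conversion of a primary nitroalkane into the carboxylic acid with nitrite in acetic acid (via the nitrolic acid), after which the 4-hydroxy acid 7 closes spontaneously to the γ-lactone; no stereocentre is touched, so the C7 and C9 arms are cis to each other and trans to the C8 side chain.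

**Step 5**
Reactants: 8 (3R,4R,5S)-3-{2-[(tert-butyldimethylsilyl)oxy]ethyl}-4-[(2S)-6-methylhept-5-en-2-yl]-5-(prop-2-yn-1-yl)oxolan-2-one
Product: 9 (3R,4R,5S)-3-{2-[(tert-butyldimethylsilyl)oxy]ethyl}-5-[(2E)-4-hydroxy-2-methylbut-2-en-1-yl]-4-[(2S)-6-methylhept-5-en-2-yl]oxolan-2-one
Conditions: Me3Al, Cp2ZrCl2 (25 mol%), H2O (1 equiv), CH2Cl2, −25 °C; then (CH2O)n, THF, −25 °C → rt; Rochelle salt
Reagents that add atoms: trimethylaluminium, C[Al](C)C; paraformaldehyde (as formaldehyde), C=O
Why: Negishi zirconium-catalysed carboalumination: syn addition of Me–Al across the terminal alkyne (methyl to the internal carbon) and trapping of the alkenylalane with formaldehyde with retention fixes the E geometry of C4=C5; the lactone should tolerate Me3Al at −25 °C under the water-accelerated protocol.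

**Step 6**
Reactants: 9 (3R,4R,5S)-3-{2-[(tert-butyldimethylsilyl)oxy]ethyl}-5-[(2E)-4-hydroxy-2-methylbut-2-en-1-yl]-4-[(2S)-6-methylhept-5-en-2-yl]oxolan-2-one
Product: 10 (3R,4R,5S)-3-{2-[(tert-butyldimethylsilyl)oxy]ethyl}-5-[(2E)-4-chloro-2-methylbut-2-en-1-yl]-4-[(2S)-6-methylhept-5-en-2-yl]oxolan-2-one
Conditions: NCS, Me2S, CH2Cl2, −20 → 0 °C
Reagents that add atoms: N-chlorosuccinimide, O=C1CCC(=O)N1Cl
Why: Corey–Kim chlorination: the alkoxysulfonium salt is displaced by chloride in an SN2 manner, which converts primary allylic alcohols into chlorides without allylic transposition or loss of E geometry.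

**Step 7**
Reactants: 10 (3R,4R,5S)-3-{2-[(tert-butyldimethylsilyl)oxy]ethyl}-5-[(2E)-4-chloro-2-methylbut-2-en-1-yl]-4-[(2S)-6-methylhept-5-en-2-yl]oxolan-2-one
Product: 11 (3R,4R,5S)-5-[(2E)-4-chloro-2-methylbut-2-en-1-yl]-3-(2-hydroxyethyl)-4-[(2S)-6-methylhept-5-en-2-yl]oxolan-2-one
Conditions: HF·pyridine, THF, 0 °C
Reagents that add atoms: none
Why: Fluoride-mediated cleavage of a primary TBS ether; the mildly acidic reagent should leave the allylic chloride and the lactone untouched.

**Step 8**
Reactants: 11 (3R,4R,5S)-5-[(2E)-4-chloro-2-methylbut-2-en-1-yl]-3-(2-hydroxyethyl)-4-[(2S)-6-methylhept-5-en-2-yl]oxolan-2-one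
Product: 12 2-{(3R,4R,5S)-5-[(2E)-4-chloro-2-methylbut-2-en-1-yl]-4-[(2S)-6-methylhept-5-en-2-yl]-2-oxooxolan-3-yl}acetaldehyde
Conditions: Dess–Martin periodinane, CH2Cl2, 0 °C → rt; aq. NaHCO3/Na2S2O3 work-up
Reagents that add atoms: none
Why: Dess–Martin oxidation of the primary alcohol under near-neutral conditions should give the aldehyde without epimerising C9 or disturbing the allylic chloride.

**Step 9**
Reactants: 12 2-{(3R,4R,5S)-5-[(2E)-4-chloro-2-methylbut-2-en-1-yl]-4-[(2S)-6-methylhept-5-en-2-yl]-2-oxooxolan-3-yl}acetaldehyde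
Product: 15 S-[2-{(3S,4R,5S)-5-[(2E)-4-chloro-2-methylbut-2-en-1-yl]-4-[(2S)-6-methylhept-5-en-2-yl]-2-oxooxolan-3-yl}-3-oxopropyl] ethanethioate (both C1 epimers), via Mannich base 13 (not isolated), via enal 14 (not isolated)
Conditions: Me2N=CH2+ I−, i-Pr2NEt, CH2Cl2, rt; aq. wash; then AcSH, CH2Cl2, 0 °C → rt (no base)
Reagents that add atoms: Eschenmoser's salt (N,N-dimethylmethyleneiminium iodide), C=[N+](C)C.[I-]; thioacetic acid, CC(=O)S
Why: Mannich reaction with Eschenmoser's salt and β-elimination of dimethylamine gives the 2-substituted acrolein 14 (α-methylenation, the new carbon being C2), to which thioacetic acid adds without base in a thia-Michael reaction, placing sulfur on C2; the new C1 centre forms unselectively, which is harmless because C1 becomes sp2 in step 15.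

**Step 10**
Reactants: 15 S-[2-{(3S,4R,5S)-5-[(2E)-4-chloro-2-methylbut-2-en-1-yl]-4-[(2S)-6-methylhept-5-en-2-yl]-2-oxooxolan-3-yl}-3-oxopropyl] ethanethioate
Product: 16 S-[2-{(3S,4R,5S)-5-[(2E)-4-chloro-2-methylbut-2-en-1-yl]-4-[(2S)-6-methylhept-5-en-2-yl]-2-oxooxolan-3-yl}-3,3-dimethoxypropyl] ethanethioate (both C1 epimers)
Conditions: HC(OMe)3, PPTS (cat.), CH2Cl2/MeOH, rt
Reagents that add atoms: trimethyl orthoformate, COC(OC)OC
Why: Acid-catalysed acetalisation with the orthoformate masks the aldehyde, so that the thiolate liberated in step 11 cannot be lost by retro-thia-Michael elimination and the carbonyl carbon survives the strongly basic key step.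

**Step 11**
Reactants: 16 S-[2-{(3S,4R,5S)-5-[(2E)-4-chloro-2-methylbut-2-en-1-yl]-4-[(2S)-6-methylhept-5-en-2-yl]-2-oxooxolan-3-yl}-3,3-dimethoxypropyl] ethanethioate
Product: 17 (1S,6E,9S,12R)-2-(dimethoxymethyl)-7-methyl-12-[(2S)-6-methylhept-5-en-2-yl]-10-oxa-4-thiabicyclo[7.2.1]dodec-6-en-11-one (both C2-position epimers, i.e. C1 of the target)
Conditions: K2CO3, degassed MeOH/THF, syringe-pump addition to 1 mM, rt
Reagents that add atoms: none
Why: Methanolysis of the thioacetate liberates the thiolate, which closes the ten-membered ring by intramolecular SN2 displacement of the primary allylic chloride (10-exo-tet) under high dilution; the two arms are cis on the lactone, the long C–S bonds and the E-alkene ease medium-ring closure, and no stereocentre is formed.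

**Step 12**
Reactants: 17 (1S,6E,9S,12R)-2-(dimethoxymethyl)-7-methyl-12-[(2S)-6-methylhept-5-en-2-yl]-10-oxa-4-thiabicyclo[7.2.1]dodec-6-en-11-one
Product: 18 the corresponding 4,4-dioxide (ten-membered cyclic sulfone, SO2 between C2H2 and allylic C3H2)
Conditions: TPAP (5 mol%), NMO, 4 Å MS, MeCN, rt
Reagents that add atoms: N-methylmorpholine N-oxide, C[N+]1([O-])CCOCC1
Why: Catalytic perruthenate/NMO oxidation takes the sulfide through the sulfoxide to the sulfone under neutral, anhydrous conditions, which is chemoselective for sulfur over the trisubstituted alkenes and spares the acetal.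

**Step 13**
Reactants: 18 ten-membered cyclic sulfone (4,4-dioxide of 17)
Product: 21 (1S,3Z,5E,8S,11R)-2-(dimethoxymethyl)-6-methyl-11-[(2S)-6-methylhept-5-en-2-yl]-9-oxabicyclo[6.2.1]undeca-3,5-dien-10-one (both C1 epimers), via bromo sulfone 19 (not isolated), via episulfone 20 (not isolated)
Conditions: CBr2F2, KOH/Al2O3, t-BuOH/CH2Cl2, 0 °C → rt; then pH 4 phosphate buffer
Reagents that add atoms: none
Why: Ramberg–Bäcklund rearrangement under halogenative (Chan-type) conditions: KOH deprotonates the more acidic allylic α-CH2 (C3), the carbanion is brominated by CBr2F2 (19), a second deprotonation at C2 displaces bromide to give the thiirane 1,1-dioxide 20, and cheletropic loss of SO2 leaves the C2=C3 double bond. The closest precedents are Ramberg–Bäcklund contractions of medium-ring cyclic sulfones to cycloalkenes and of allylic sulfones to 1,3-dienes. The ring that changes size is closed by the 1,3-elimination (3-exo-tet attack of the C2 carbanion on C3–Br), which turns the ten-membered thiacycle into the nine-membered carbocycle fused to the transient three-membered ring. No stereocentre is created; the new alkene should be Z because only the cis-fused episulfone is accessible next to the existing E C4=C5 bond (the trans isomer would lead to an E,E-diene in a nine-membered ring), so the strained (2Z,4E)-diene is completed in the same operation. The step needs regioconvergence (bromination at C3 or C2 gives the same alkene), retention at C7/C8/C9 (secured by the cis-bridging lactone, whose bridgehead C9 cannot invert without prohibitive strain; any saponified hydroxy acid relactonises on acidic work-up) and a base-stable aldehyde equivalent (the dimethyl acetal).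

**Step 14**
Reactants: 21 (1S,3Z,5E,8S,11R)-2-(dimethoxymethyl)-6-methyl-11-[(2S)-6-methylhept-5-en-2-yl]-9-oxabicyclo[6.2.1]undeca-3,5-dien-10-one
Product: 22 (1S,3Z,5E,8S,11R)-6-methyl-11-[(2S)-6-methylhept-5-en-2-yl]-10-oxo-9-oxabicyclo[6.2.1]undeca-3,5-diene-2-carbaldehyde (both C1 epimers)
Conditions: PPTS (cat.), acetone/H2O (10:1), 40 °C; crude product used at once
Reagents that add atoms: water, O
Why: Mild acid-catalysed hydrolysis of the dimethyl acetal releases the aldehyde; PPTS is weak enough to leave the lactone and the (Z,E)-diene alone, and immediate use of the crude aldehyde should avoid isomerisation into conjugation.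

**Step 15**
Reactants: 22 (1S,3Z,5E,8S,11R)-6-methyl-11-[(2S)-6-methylhept-5-en-2-yl]-10-oxo-9-oxabicyclo[6.2.1]undeca-3,5-diene-2-carbaldehyde
Product: 23 (Z)-[(1S,3Z,5E,8S,11R)-6-methyl-11-[(2S)-6-methylhept-5-en-2-yl]-10-oxo-9-oxabicyclo[6.2.1]undeca-3,5-dien-2-ylidene]methyl acetate (CNP0287742.1)
Conditions: Ac2O, Et3N, DMAP (cat.), CH2Cl2, 0 °C
Reagents that add atoms: acetic anhydride, CC(=O)OC(C)=O
Why: DMAP-catalysed O-acetylation of the extended dienolate of the α-dienyl aldehyde (enol acetylation): the enolate oxygen should sit anti to the C2=C3 vinyl group and syn to C9–H (W-shaped dienolate, as in dienyl acetates made from α-substituted unsaturated aldehydes), which gives the (Z)-acetoxymethylidene geometry and removes the C1 stereocentre, so both epimers of 22 converge.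

**Compound list**

1 | 3-[(tert-butyldimethylsilyl)oxy]propanal | O=CCCO[Si](C)(C)C(C)(C)C | starting material
2 | rac-4-[(tert-butyldimethylsilyl)oxy]-1-nitrobutan-2-ol | OC(C[N+](=O)[O-])CCO[Si](C)(C)C(C)(C)C | intermediate
3 | (E)-tert-butyldimethyl[(4-nitrobut-3-en-1-yl)oxy]silane | [O-][N+](=O)/C=C/CCO[Si](C)(C)C(C)(C)C | intermediate
4 | (S)-citronellal, (3S)-3,7-dimethyloct-6-enal | O=CC[C@@H](C)CCC=C(C)C | starting material
5 | (2R,3R)-5-[(tert-butyldimethylsilyl)oxy]-2-[(2S)-6-methylhept-5-en-2-yl]-3-(nitromethyl)pentanal | O=C[C@H]([C@@H](C)CCC=C(C)C)[C@H](C[N+](=O)[O-])CCO[Si](C)(C)C(C)(C)C | intermediate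
6 | (4S,5R,6R)-8-[(tert-butyldimethylsilyl)oxy]-5-[(2S)-6-methylhept-5-en-2-yl]-6-(nitromethyl)oct-1-yn-4-ol | C#CC[C@H](O)[C@H]([C@@H](C)CCC=C(C)C)[C@H](C[N+](=O)[O-])CCO[Si](C)(C)C(C)(C)C | intermediate
7 | (2R,3R,4S)-2-{2-[(tert-butyldimethylsilyl)oxy]ethyl}-4-hydroxy-3-[(2S)-6-methylhept-5-en-2-yl]hept-6-ynoic acid | C#CC[C@H](O)[C@H]([C@@H](C)CCC=C(C)C)[C@H](C(=O)O)CCO[Si](C)(C)C(C)(C)C | intermediate
8 | (3R,4R,5S)-3-{2-[(tert-butyldimethylsilyl)oxy]ethyl}-4-[(2S)-6-methylhept-5-en-2-yl]-5-(prop-2-yn-1-yl)oxolan-2-one | O=C1O[C@@H](CC#C)[C@H]([C@@H](C)CCC=C(C)C)[C@H]1CCO[Si](C)(C)C(C)(C)C | intermediate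
9 | (3R,4R,5S)-3-{2-[(tert-butyldimethylsilyl)oxy]ethyl}-5-[(2E)-4-hydroxy-2-methylbut-2-en-1-yl]-4-[(2S)-6-methylhept-5-en-2-yl]oxolan-2-one | O=C1O[C@@H](C/C(C)=C/CO)[C@H]([C@@H](C)CCC=C(C)C)[C@H]1CCO[Si](C)(C)C(C)(C)C | intermediate
10 | (3R,4R,5S)-3-{2-[(tert-butyldimethylsilyl)oxy]ethyl}-5-[(2E)-4-chloro-2-methylbut-2-en-1-yl]-4-[(2S)-6-methylhept-5-en-2-yl]oxolan-2-one | O=C1O[C@@H](C/C(C)=C/CCl)[C@H]([C@@H](C)CCC=C(C)C)[C@H]1CCO[Si](C)(C)C(C)(C)C | intermediate
11 | (3R,4R,5S)-5-[(2E)-4-chloro-2-methylbut-2-en-1-yl]-3-(2-hydroxyethyl)-4-[(2S)-6-methylhept-5-en-2-yl]oxolan-2-one | O=C1O[C@@H](C/C(C)=C/CCl)[C@H]([C@@H](C)CCC=C(C)C)[C@H]1CCO | intermediate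
12 | 2-{(3R,4R,5S)-5-[(2E)-4-chloro-2-methylbut-2-en-1-yl]-4-[(2S)-6-methylhept-5-en-2-yl]-2-oxooxolan-3-yl}acetaldehyde | O=C1O[C@@H](C/C(C)=C/CCl)[C@H]([C@@H](C)CCC=C(C)C)[C@H]1CC=O | intermediate
13 | Mannich base: 3-(dimethylamino)-2-{(3S,4R,5S)-5-[(2E)-4-chloro-2-methylbut-2-en-1-yl]-4-[(2S)-6-methylhept-5-en-2-yl]-2-oxooxolan-3-yl}propanal (both C1 epimers) | O=C1O[C@@H](C/C(C)=C/CCl)[C@H]([C@@H](C)CCC=C(C)C)[C@H]1C(CN(C)C)C=O | intermediate
14 | enal: 2-{(3S,4R,5S)-5-[(2E)-4-chloro-2-methylbut-2-en-1-yl]-4-[(2S)-6-methylhept-5-en-2-yl]-2-oxooxolan-3-yl}prop-2-enal | O=C1O[C@@H](C/C(C)=C/CCl)[C@H]([C@@H](C)CCC=C(C)C)[C@H]1C(=C)C=O | intermediate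
15 | S-[2-{(3S,4R,5S)-5-[(2E)-4-chloro-2-methylbut-2-en-1-yl]-4-[(2S)-6-methylhept-5-en-2-yl]-2-oxooxolan-3-yl}-3-oxopropyl] ethanethioate (both C1 epimers) | O=C1O[C@@H](C/C(C)=C/CCl)[C@H]([C@@H](C)CCC=C(C)C)[C@H]1C(C=O)CSC(C)=O | intermediate
16 | S-[2-{(3S,4R,5S)-5-[(2E)-4-chloro-2-methylbut-2-en-1-yl]-4-[(2S)-6-methylhept-5-en-2-yl]-2-oxooxolan-3-yl}-3,3-dimethoxypropyl] ethanethioate (both C1 epimers) | O=C1O[C@@H](C/C(C)=C/CCl)[C@H]([C@@H](C)CCC=C(C)C)[C@H]1C(CSC(C)=O)C(OC)OC | intermediate
17 | (1S,6E,9S,12R)-2-(dimethoxymethyl)-7-methyl-12-[(2S)-6-methylhept-5-en-2-yl]-10-oxa-4-thiabicyclo[7.2.1]dodec-6-en-11-one (both C1 epimers) | COC(OC)C1CSC/C=C(\C)C[C@@H]2OC(=O)[C@H]1[C@H]2[C@@H](C)CCC=C(C)C | intermediate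
18 | (1S,6E,9S,12R)-2-(dimethoxymethyl)-7-methyl-12-[(2S)-6-methylhept-5-en-2-yl]-10-oxa-4-thiabicyclo[7.2.1]dodec-6-en-11-one 4,4-dioxide (both C1 epimers) | COC(OC)C1CS(=O)(=O)C/C=C(\C)C[C@@H]2OC(=O)[C@H]1[C@H]2[C@@H](C)CCC=C(C)C | intermediate
19 | α-bromo sulfone: 18 with bromine on the allylic α-carbon C3 (epimers at C1 and C3) | COC(OC)C1CS(=O)(=O)C(Br)/C=C(\C)C[C@@H]2OC(=O)[C@H]1[C@H]2[C@@H](C)CCC=C(C)C | intermediate
20 | episulfone: thiirane 1,1-dioxide spanning C2 and C3 of the nine-membered carbocycle (cis-fused) | COC(OC)C1C3C(S3(=O)=O)/C=C(\C)C[C@@H]2OC(=O)[C@H]1[C@H]2[C@@H](C)CCC=C(C)C | intermediate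
21 | (1S,3Z,5E,8S,11R)-2-(dimethoxymethyl)-6-methyl-11-[(2S)-6-methylhept-5-en-2-yl]-9-oxabicyclo[6.2.1]undeca-3,5-dien-10-one (both C1 epimers) | COC(OC)C1/C=C\C=C(/C)C[C@@H]2OC(=O)[C@H]1[C@H]2[C@@H](C)CCC=C(C)C | intermediate
22 | (1S,3Z,5E,8S,11R)-6-methyl-11-[(2S)-6-methylhept-5-en-2-yl]-10-oxo-9-oxabicyclo[6.2.1]undeca-3,5-diene-2-carbaldehyde (both C1 epimers) | O=CC1/C=C\C=C(/C)C[C@@H]2OC(=O)[C@H]1[C@H]2[C@@H](C)CCC=C(C)C | intermediate
23 | (Z)-[(1S,3Z,5E,8S,11R)-6-methyl-11-[(2S)-6-methylhept-5-en-2-yl]-10-oxo-9-oxabicyclo[6.2.1]undeca-3,5-dien-2-ylidene]methyl acetate (CNP0287742.1) | CC(=O)O/C=C1/C=C\C=C(/C)C[C@@H]2OC(=O)[C@H]1[C@H]2[C@@H](C)CCC=C(C)C | target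

**Step count and risks**

Total step count: 15. Longest linear sequence: 15 steps (1 → 23; citronellal 4 enters at step 2).

Steps most likely to fail:

Step 13 (ring contraction). Halogenation and 1,3-elimination may not be balanced in one pot: over-bromination, transannular γ-alkylation of the allyl sulfonyl anion, or lactone saponification outrunning the rearrangement. The fallback separates the two events and sets out from sulfone 18. Deprotonation with LiHMDS (THF, −78 °C) and chlorination with hexachloroethane should give the isolable α-chloro sulfone F1. Treatment with KOt-Bu in THF (−78 → 0 °C, anhydrous classical Ramberg–Bäcklund) should then give the diene, returning to the route at 21.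

Step 11 (ten-membered ring closure). The irreversible S-alkylation may be outrun by intermolecular thioether formation (oligomerisation). The fallback moves ring closure to a reversible bond and sets out from 16. KSAc in DMF should replace the chloride to give the bis(thioacetate) F2. K2CO3/MeOH followed by I2 under high dilution should close the eleven-membered cyclic disulfide F3, where thiolate–disulfide exchange corrects oligomers. Sulfur extrusion with tris(diethylamino)phosphine (benzene, rt) should then contract the disulfide to the sulfide, returning to the route at 17.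

Step 15 (enol acetate geometry). O-acylation may show poor control of the enol geometry, or the aldehyde may isomerise into conjugation before it is trapped. The fallback fixes the geometry on an isolable intermediate and sets out from 22. TBSOTf/Et3N (CH2Cl2, −78 °C) should give the silyl enol ether F4; the Z isomer is separated and any E isomer is hydrolysed back to 22 and recycled. Fluoride-triggered desilylative acetylation (TBAT, Ac2O, THF, −40 °C) should then deliver the enol acetate with retention of geometry, returning to the route at 23.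

**Further compounds**

F1 | step 13 | α-chloro sulfone: 18 with chlorine on the allylic α-carbon C3 | COC(OC)C1CS(=O)(=O)C(Cl)/C=C(\C)C[C@@H]2OC(=O)[C@H]1[C@H]2[C@@H](C)CCC=C(C)C
F2 | step 11 | bis(thioacetate): 16 with the allylic chloride replaced by acetylsulfanyl | O=C1O[C@@H](C/C(C)=C/CSC(C)=O)[C@H]([C@@H](C)CCC=C(C)C)[C@H]1C(CSC(C)=O)C(OC)OC
F3 | step 11 | eleven-membered cyclic disulfide (S–S between C2 and C3), lactone-bridged | COC(OC)C1CSSC/C=C(\C)C[C@@H]2OC(=O)[C@H]1[C@H]2[C@@H](C)CCC=C(C)C
F4 | step 15 | (Z)-tert-butyldimethylsilyl enol ether of aldehyde 22 | CC(C)(C)[Si](C)(C)O/C=C1/C=C\C=C(/C)C[C@@H]2OC(=O)[C@H]1[C@H]2[C@@H](C)CCC=C(C)C
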